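A direct plan would grow the chain from ring A by copper-catalysed Ullmann etherification of perbenzylated phenols with bromobenzaldehydes, would turn each formyl group into the next phenol by Baeyer–Villiger (Dakin) oxidation, and would end with hydrogenolysis of eighteen benzyl ethers. Its weakest steps would be:
- the Ullmann coupling of the 2,6-disubstituted dimer phenol A2 with the ortho-formyl bromide A1, needed again on the tetramer, because a tri-ortho-substituted ether would have to form near 100 °C against debromination and aldehyde decay;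
- the peracid oxidation, repeated on ever larger electron-rich polyethers, because ring oxidation to quinones would compete;
- the six-step preparation of the ring A phenol A3, which would add length without complexity.

The new route does not couple the pentaoxygenated rings C and E; each is grown on the phenol oxygen of the ring before it. Numbered from the carbon on that oxygen, C3 to C6 with their four oxygens are the carbons of a squarate, and C1 (aryloxy) and C2 (hydrogen) are the carbons of an aryloxyacetylene. A lithium aryloxyacetylide is added to dimethyl squarate; semi-hydrogenation and a thermal 4π ring opening/6π ring closure then give the whole ring in one operation, with five oxygens in place, the tri-ortho-substituted diaryl ether already present and C6–OH as the only free phenol. Hindered Ullmann coupling to a formyl bromide, peracid oxidation and a synthesis of ring A have no counterpart.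

Key step: step 7

Remark: the target is achiral; rings are lettered A to G from the 2,4,6-trihydroxyphenoxy end, rings B to G are numbered from the carbon bound to the oxygen of the preceding ring, and the racemic cyclobutenone centre and the E/Z vinyl ethers met on the way are erased on aromatization.

Step 1
Reactants: 1 4-bromo-2,6-dimethoxyphenol
Product: 2 (4-bromo-2,6-dimethoxyphenoxy)tri(propan-2-yl)silane
Conditions: iPr3SiCl (1.2 equiv), imidazole (2.5 equiv), DMF, 40 °C
Reagents that add atoms: chlorotri(propan-2-yl)silane CC(C)[Si](Cl)(C(C)C)C(C)C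
Why: Silylation of the phenol (substitution at silicon); the bulky silyl ether should survive n-BuLi, dilute acid and the copper coupling, and is the only group on ring B that fluoride removes.

Step 2
Reactants: 2 (4-bromo-2,6-dimethoxyphenoxy)tri(propan-2-yl)silane
Product: 5 {3,5-dimethoxy-4-[tri(propan-2-yl)silyloxy]phenyl}boronic acid, via aryllithium 3 (not isolated), via lithium triisopropoxyborate 4 (not isolated)
Conditions: n-BuLi (1.05 equiv), THF, −78 °C; B(OiPr)3 (1.5 equiv), −78 °C → rt; then 1 M HCl, 0 °C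
Reagents that add atoms: triisopropyl borate CC(C)OB(OC(C)C)OC(C)C; water O
Why: Bromine–lithium exchange at −78 °C outruns attack at silicon or ortho-metalation, and borate trapping followed by hydrolysis is the standard boronic acid synthesis.

Step 3
Reactants: 6 2,4,6-trimethoxyphenol; 5 {3,5-dimethoxy-4-[tri(propan-2-yl)silyloxy]phenyl}boronic acid (2 equiv)
Product: 7 [2,6-dimethoxy-4-(2,4,6-trimethoxyphenoxy)phenoxy]tri(propan-2-yl)silane
Conditions: Cu(OAc)2 (1.0 equiv), pyridine (5 equiv), 4 Å molecular sieves, CH2Cl2, dry air, rt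
Reagents that add atoms: none
Why: Chan–Lam–Evans oxidative C–O coupling (aryl transfer from boron to copper, reductive elimination from a trivalent copper aryl phenoxide) runs at room temperature and tolerates the two ortho methoxy groups of 6 because the boron-bearing carbon of 5 has no ortho substituent, while the para methoxy group of 6 blocks oxidative phenol dimerisation.

Step 4
Reactants: 7 [2,6-dimethoxy-4-(2,4,6-trimethoxyphenoxy)phenoxy]tri(propan-2-yl)silane
Product: 8 2,6-dimethoxy-4-(2,4,6-trimethoxyphenoxy)phenol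
Conditions: Bu4NF (1.1 equiv), THF, 0 °C, Ar; then AcOH
Reagents that add atoms: none
Why: Fluoride-induced Si–O cleavage leaves methyl and diaryl ethers untouched, and the acid quench under Ar keeps the electron-rich phenoxide from air oxidation.

Step 5
Reactants: 8 2,6-dimethoxy-4-(2,4,6-trimethoxyphenoxy)phenol; 9 trichloroethylene (2 equiv)
Product: 10 2-{[(E)-1,2-dichloroethenyl]oxy}-1,3-dimethoxy-5-(2,4,6-trimethoxyphenoxy)benzene
Conditions: K2CO3 (2.5 equiv), DMF, 70 °C, Ar
Reagents that add atoms: none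
Why: Base takes HCl from trichloroethylene to give dichloroacetylene in the flask, to which the phenoxide adds anti (nucleophilic addition, then protonation) to give the E vinyl ether; this rod-shaped electrophile does not feel the two ortho methoxy groups, so the oxygen–carbon bond that becomes the ring B–O–C1 (ring C) ether is made without a metal.

Step 6
Reactants: 10 2-{[(E)-1,2-dichloroethenyl]oxy}-1,3-dimethoxy-5-(2,4,6-trimethoxyphenoxy)benzene; 11 dimethyl squarate (1.3 equiv)
Product: 14 4-{[2,6-dimethoxy-4-(2,4,6-trimethoxyphenoxy)phenoxy]ethynyl}-2,3,4-trimethoxycyclobut-2-en-1-one (racemic), via lithium acetylide 12 (not isolated), via lithium alkoxide 13 (not isolated)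
Conditions: n-BuLi (2.1 equiv), THF, −78 → −40 °C; cannulated into 11, THF, −78 °C; then MeOTf (3 equiv), −78 → 0 °C
Reagents that add atoms: methyl trifluoromethanesulfonate COS(=O)(=O)C(F)(F)F
Why: Dehydrochlorination and chlorine–lithium exchange give the lithium aryloxyacetylide (trichloroethylene route to ynol ethers), which adds 1,2 to one of the two equivalent carbonyl groups of the squarate at −78 °C, and O-methylation of the tertiary lithium alkoxide in the flask fixes the later C3 oxygen as its methyl ether; the new quaternary stereocentre forms as a racemate and is erased in step 7.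

Step 7
Reactants: 14 4-{[2,6-dimethoxy-4-(2,4,6-trimethoxyphenoxy)phenoxy]ethynyl}-2,3,4-trimethoxycyclobut-2-en-1-one
Product: 17 6-[2,6-dimethoxy-4-(2,4,6-trimethoxyphenoxy)phenoxy]-2,3,4-trimethoxyphenol, via Z-alkenylcyclobutenone 15 (not isolated), via dienylketene 16 (not isolated)
Conditions: H2 (1 atm), Pd/CaCO3 poisoned with Pb(OAc)2, quinoline, toluene, rt, to 1 equiv H2; filtered under Ar; filtrate 110 °C
Reagents that add atoms: none
Why: Syn delivery of H2 on the poisoned palladium surface stops at the Z enol ether 15; on heating, the cyclobutenone opens in a conrotatory 4π process in which the donor methoxy group at C4 rotates outward and so turns the aryloxyvinyl group inward, toward the ketene of 16. Thermal 6π electrocyclisation then joins the ketene carbon to the aryloxy-bearing vinyl carbon (6-endo closure of ring C by C–C bond formation), and enolisation of the cyclohexadienone gives the phenol. The closest known reaction is the Moore–Liebeskind ring expansion of 4-alkenyl-4-alkoxycyclobutenones to monoprotected hydroquinones. No stereocentre results, since the racemic C4 and the Z alkene end as sp2 ring carbons. Regiochemistry is written into the connectivity: the squarate carbons become C3 to C6, the methylated carbinol carbon becomes C3–OMe, the ketene carbonyl becomes the only free hydroxyl at C6 next to the aryloxy-bearing C1, and the vinyl CH becomes C2–H. The selectivities needed are chemoselective alkyne reduction, secured by the lead- and quinoline-poisoned catalyst, and inward rotation of the alkenyl group, secured by the outward preference of the C4 oxygen substituent.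

Step 8
Reactants: 18 2,3-dimethoxyphenol
Product: 19 (2,3-dimethoxyphenoxy)tri(propan-2-yl)silane
Conditions: iPr3SiCl (1.2 equiv), imidazole (2.5 equiv), DMF, rt
Reagents that add atoms: chlorotri(propan-2-yl)silane CC(C)[Si](Cl)(C(C)C)C(C)C
Why: Silylation of the phenol (substitution at silicon) masks the later C5 oxygen of ring D and adds bulk that steers the borylation of step 9.

Step 9
Reactants: 19 (2,3-dimethoxyphenoxy)tri(propan-2-yl)silane
Product: 21 {3,4-dimethoxy-5-[tri(propan-2-yl)silyloxy]phenyl}boronic acid, via pinacol boronate 20 (not isolated)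
Conditions: [Ir(OMe)(cod)]2 (1.5 mol %), 4,4′-di-tert-butyl-2,2′-bipyridine (3 mol %), B2pin2 (1.0 equiv), THF, 80 °C; then NaIO4 (3 equiv), THF/H2O, rt; then 1 M HCl, rt
Reagents that add atoms: bis(pinacolato)diboron CC1(C)OB(OC1(C)C)B1OC(C)(C)C(C)(C)O1; water O
Why: Iridium-catalysed aromatic C–H borylation is steered by sterics, and C5 of 19 is the only ring C–H without an ortho substituent, so boron enters exactly where ring D must join ring C; periodate cleaves the pinacol released on hydrolysis and so drives the ester to the boronic acid.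

Step 10
Reactants: 17 6-[2,6-dimethoxy-4-(2,4,6-trimethoxyphenoxy)phenoxy]-2,3,4-trimethoxyphenol; 21 {3,4-dimethoxy-5-[tri(propan-2-yl)silyloxy]phenyl}boronic acid (3 equiv)
Product: 22 rings A–D silyl ether (17 O-arylated at its free hydroxyl by the 3,4-dimethoxy-5-[tri(propan-2-yl)silyloxy]phenyl group)
Conditions: Cu(OAc)2 (1.5 equiv), pyridine (5 equiv), 4 Å molecular sieves, CH2Cl2, dry air, rt
Reagents that add atoms: none
Why: Chan–Lam–Evans coupling as in step 3; the phenol oxygen of 17 is flanked by aryloxy and methoxy groups, but the aryl group on copper has no ortho substituent, which is the combination this coupling tolerates, and the silyl, methyl and diaryl ethers are inert.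

Step 11
Reactants: 22 rings A–D silyl ether
Product: 23 rings A–D phenol (3-hydroxy-4,5-dimethoxyphenyl ether of 17)
Conditions: Bu4NF (1.1 equiv), THF, 0 °C, Ar; then AcOH
Reagents that add atoms: none
Why: Fluoride-induced Si–O cleavage frees only the C5 hydroxyl of ring D, on which ring E is to be grown.

Step 12
Reactants: 23 rings A–D phenol; 9 trichloroethylene (2 equiv)
Product: 24 rings A–D (E)-1,2-dichloroethenyl ether
Conditions: K2CO3 (2.5 equiv), DMF, 70 °C, Ar
Reagents that add atoms: none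
Why: Anti addition of the phenoxide to dichloroacetylene formed in the flask, as in step 5, gives the E vinyl ether, and only the one free hydroxyl can react.

Step 13
Reactants: 24 rings A–D (E)-1,2-dichloroethenyl ether; 11 dimethyl squarate (1.3 equiv)
Product: 27 rings A–D 4-(aryloxyethynyl)-2,3,4-trimethoxycyclobut-2-en-1-one (racemic), via lithium acetylide 25 (not isolated), via lithium alkoxide 26 (not isolated)
Conditions: n-BuLi (2.1 equiv), THF, −78 → −40 °C; cannulated into 11, THF, −78 °C; then MeOTf (3 equiv), −78 → 0 °C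
Reagents that add atoms: methyl trifluoromethanesulfonate COS(=O)(=O)C(F)(F)F
Why: Ynol ether acetylide formation, 1,2-addition to the squarate and O-methylation in the flask, as in step 6; the aryl methyl and diaryl ethers are inert to n-BuLi at −78 °C, and the racemic centre is erased in step 14.

Step 14
Reactants: 27 rings A–D 4-(aryloxyethynyl)-2,3,4-trimethoxycyclobut-2-en-1-one
Product: 30 rings A–E phenol (2-hydroxy-3,4,5-trimethoxyphenyl ether of 23), via Z-alkenylcyclobutenone 28 (not isolated), via dienylketene 29 (not isolated)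
Conditions: H2 (1 atm), Pd/CaCO3 poisoned with Pb(OAc)2, quinoline, toluene, rt, to 1 equiv H2; filtered under Ar; filtrate 110 °C
Reagents that add atoms: none
Why: The same Lindlar semi-hydrogenation and Moore–Liebeskind 4π opening/6π closure as in step 7 builds ring E on the C5 oxygen of ring D; 27 holds no benzyl ether or other reducible group, and its stereocentre and the Z alkene of 28 are erased on aromatization.

Step 15
Reactants: 1 4-bromo-2,6-dimethoxyphenol; 31 (3,4,5-trimethoxyphenyl)boronic acid (2 equiv)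
Product: 32 5-bromo-1,3-dimethoxy-2-(3,4,5-trimethoxyphenoxy)benzene
Conditions: Cu(OAc)2 (1.0 equiv), pyridine (5 equiv), 4 Å molecular sieves, CH2Cl2, dry air, rt
Reagents that add atoms: none
Why: Chan–Lam–Evans coupling; the bromine para to the hydroxyl of 1 blocks oxidative para coupling of this 2,6-dimethoxyphenol and is untouched by divalent copper at room temperature.

Step 16
Reactants: 32 5-bromo-1,3-dimethoxy-2-(3,4,5-trimethoxyphenoxy)benzene
Product: 35 [3,5-dimethoxy-4-(3,4,5-trimethoxyphenoxy)phenyl]boronic acid, via aryllithium 33 (not isolated), via lithium triisopropoxyborate 34 (not isolated)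
Conditions: n-BuLi (1.05 equiv), THF, −78 °C; B(OiPr)3 (1.5 equiv), −78 °C → rt; then 1 M HCl, 0 °C
Reagents that add atoms: triisopropyl borate CC(C)OB(OC(C)C)OC(C)C; water O
Why: Bromine–lithium exchange, borate trapping and hydrolysis, as in step 2; methyl and diaryl ethers are inert at −78 °C.

Step 17
Reactants: 30 rings A–E phenol; 35 [3,5-dimethoxy-4-(3,4,5-trimethoxyphenoxy)phenyl]boronic acid (3 equiv)
Product: 36 octadeca-O-methyl ether of the target
Conditions: Cu(OAc)2 (1.5 equiv), pyridine (5 equiv), 4 Å molecular sieves, CH2Cl2, dry air, rt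
Reagents that add atoms: none
Why: Chan–Lam–Evans coupling of the phenol at C6 of ring E with an aryl group that has no ortho substituent, as in step 10.

Step 18
Reactants: 36 octadeca-O-methyl ether of the target
Product: 37 CNP0130704.0
Conditions: BBr3 (54 equiv), CH2Cl2, −78 °C → rt, Ar; then H2O, 0 °C; reversed-phase chromatography in degassed H2O/MeOH
Reagents that add atoms: none
Why: Lewis acid ether cleavage, in which each methoxy oxygen binds boron and bromide attacks the methyl group (SN2), whereas the diaryl ether oxygens have no sp3 carbon to lose and stay.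

Compound list

1 | 4-bromo-2,6-dimethoxyphenol | COc1cc(Br)cc(OC)c1O | starting material
2 | (4-bromo-2,6-dimethoxyphenoxy)tri(propan-2-yl)silane | COc1cc(Br)cc(OC)c1O[Si](C(C)C)(C(C)C)C(C)C | intermediate
3 | {3,5-dimethoxy-4-[tri(propan-2-yl)silyloxy]phenyl}lithium | [Li]c1cc(OC)c(O[Si](C(C)C)(C(C)C)C(C)C)c(OC)c1 | intermediate (not isolated)
4 | lithium {3,5-dimethoxy-4-[tri(propan-2-yl)silyloxy]phenyl}tri(propan-2-yloxy)borate | [Li+].CC(C)O[B-](OC(C)C)(OC(C)C)c1cc(OC)c(O[Si](C(C)C)(C(C)C)C(C)C)c(OC)c1 | intermediate (not isolated)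
5 | {3,5-dimethoxy-4-[tri(propan-2-yl)silyloxy]phenyl}boronic acid (ring B donor) | OB(O)c1cc(OC)c(O[Si](C(C)C)(C(C)C)C(C)C)c(OC)c1 | intermediate
6 | 2,4,6-trimethoxyphenol | COc1cc(OC)c(O)c(OC)c1 | starting material
7 | [2,6-dimethoxy-4-(2,4,6-trimethoxyphenoxy)phenoxy]tri(propan-2-yl)silane | COc1cc(OC)c(Oc2cc(OC)c(O[Si](C(C)C)(C(C)C)C(C)C)c(OC)c2)c(OC)c1 | intermediate
8 | 2,6-dimethoxy-4-(2,4,6-trimethoxyphenoxy)phenol (rings A–B phenol) | COc1cc(OC)c(Oc2cc(OC)c(O)c(OC)c2)c(OC)c1 | intermediate
9 | trichloroethylene (1,1,2-trichloroethene) | ClC=C(Cl)Cl | starting material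
10 | 2-{[(E)-1,2-dichloroethenyl]oxy}-1,3-dimethoxy-5-(2,4,6-trimethoxyphenoxy)benzene | COc1cc(OC)c(Oc2cc(OC)c(O/C(Cl)=C\Cl)c(OC)c2)c(OC)c1 | intermediate
11 | dimethyl squarate (3,4-dimethoxycyclobut-3-ene-1,2-dione) | COC1=C(OC)C(=O)C1=O | starting material
12 | lithium [2,6-dimethoxy-4-(2,4,6-trimethoxyphenoxy)phenoxy]ethynide | COc1cc(OC)c(Oc2cc(OC)c(OC#C[Li])c(OC)c2)c(OC)c1 | intermediate (not isolated)
13 | lithium 1-{[2,6-dimethoxy-4-(2,4,6-trimethoxyphenoxy)phenoxy]ethynyl}-2,3-dimethoxy-4-oxocyclobut-2-en-1-olate (racemic) | COc1cc(OC)c(Oc2cc(OC)c(OC#CC3(O[Li])C(OC)=C(OC)C3=O)c(OC)c2)c(OC)c1 | intermediate (not isolated)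
14 | 4-{[2,6-dimethoxy-4-(2,4,6-trimethoxyphenoxy)phenoxy]ethynyl}-2,3,4-trimethoxycyclobut-2-en-1-one (racemic) | COc1cc(OC)c(Oc2cc(OC)c(OC#CC3(OC)C(OC)=C(OC)C3=O)c(OC)c2)c(OC)c1 | intermediate
15 | 4-{(Z)-2-[2,6-dimethoxy-4-(2,4,6-trimethoxyphenoxy)phenoxy]ethenyl}-2,3,4-trimethoxycyclobut-2-en-1-one (racemic) | COc1cc(OC)c(Oc2cc(OC)c(O/C=C\C3(OC)C(OC)=C(OC)C3=O)c(OC)c2)c(OC)c1 | intermediate (not isolated)
16 | (3Z,5Z)-6-[2,6-dimethoxy-4-(2,4,6-trimethoxyphenoxy)phenoxy]-2,3,4-trimethoxyhexa-1,3,5-trien-1-one | COc1cc(OC)c(Oc2cc(OC)c(O/C=C\C(OC)=C(OC)/C(OC)=C=O)c(OC)c2)c(OC)c1 | intermediate (not isolated)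
17 | 6-[2,6-dimethoxy-4-(2,4,6-trimethoxyphenoxy)phenoxy]-2,3,4-trimethoxyphenol (rings A–C phenol) | COc1cc(OC)c(Oc2cc(OC)c(Oc3cc(OC)c(OC)c(OC)c3O)c(OC)c2)c(OC)c1 | intermediate
18 | 2,3-dimethoxyphenol | COc1cccc(O)c1OC | starting material
19 | (2,3-dimethoxyphenoxy)tri(propan-2-yl)silane | COc1cccc(O[Si](C(C)C)(C(C)C)C(C)C)c1OC | intermediate
20 | 2-{3,4-dimethoxy-5-[tri(propan-2-yl)silyloxy]phenyl}-4,4,5,5-tetramethyl-1,3,2-dioxaborolane | COc1cc(B2OC(C)(C)C(C)(C)O2)cc(O[Si](C(C)C)(C(C)C)C(C)C)c1OC | intermediate (not isolated)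
21 | {3,4-dimethoxy-5-[tri(propan-2-yl)silyloxy]phenyl}boronic acid (ring D donor) | COc1cc(B(O)O)cc(O[Si](C(C)C)(C(C)C)C(C)C)c1OC | intermediate
22 | rings A–D silyl ether: 17 O-arylated by the 3,4-dimethoxy-5-[tri(propan-2-yl)silyloxy]phenyl group | COc1cc(OC)c(Oc2cc(OC)c(Oc3cc(OC)c(OC)c(OC)c3Oc4cc(OC)c(OC)c(O[Si](C(C)C)(C(C)C)C(C)C)c4)c(OC)c2)c(OC)c1 | intermediate
23 | rings A–D phenol: 3-hydroxy-4,5-dimethoxyphenyl ether of 17 | COc1cc(OC)c(Oc2cc(OC)c(Oc3cc(OC)c(OC)c(OC)c3Oc4cc(OC)c(OC)c(O)c4)c(OC)c2)c(OC)c1 | intermediate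
24 | rings A–D (E)-1,2-dichloroethenyl ether of 23 | COc1cc(OC)c(Oc2cc(OC)c(Oc3cc(OC)c(OC)c(OC)c3Oc4cc(OC)c(OC)c(O/C(Cl)=C\Cl)c4)c(OC)c2)c(OC)c1 | intermediate
25 | rings A–D lithium aryloxyethynide | COc1cc(OC)c(Oc2cc(OC)c(Oc3cc(OC)c(OC)c(OC)c3Oc4cc(OC)c(OC)c(OC#C[Li])c4)c(OC)c2)c(OC)c1 | intermediate (not isolated)
26 | rings A–D lithium 1-(aryloxyethynyl)-2,3-dimethoxy-4-oxocyclobut-2-en-1-olate (racemic) | COc1cc(OC)c(Oc2cc(OC)c(Oc3cc(OC)c(OC)c(OC)c3Oc4cc(OC)c(OC)c(OC#CC5(O[Li])C(OC)=C(OC)C5=O)c4)c(OC)c2)c(OC)c1 | intermediate (not isolated)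
27 | rings A–D 4-(aryloxyethynyl)-2,3,4-trimethoxycyclobut-2-en-1-one (racemic) | COc1cc(OC)c(Oc2cc(OC)c(Oc3cc(OC)c(OC)c(OC)c3Oc4cc(OC)c(OC)c(OC#CC5(OC)C(OC)=C(OC)C5=O)c4)c(OC)c2)c(OC)c1 | intermediate
28 | rings A–D 4-[(Z)-2-(aryloxy)ethenyl]-2,3,4-trimethoxycyclobut-2-en-1-one (racemic) | COc1cc(OC)c(Oc2cc(OC)c(Oc3cc(OC)c(OC)c(OC)c3Oc4cc(OC)c(OC)c(O/C=C\C5(OC)C(OC)=C(OC)C5=O)c4)c(OC)c2)c(OC)c1 | intermediate (not isolated)
29 | rings A–D (3Z,5Z)-6-(aryloxy)-2,3,4-trimethoxyhexa-1,3,5-trien-1-one | COc1cc(OC)c(Oc2cc(OC)c(Oc3cc(OC)c(OC)c(OC)c3Oc4cc(OC)c(OC)c(O/C=C\C(OC)=C(OC)/C(OC)=C=O)c4)c(OC)c2)c(OC)c1 | intermediate (not isolated)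
30 | rings A–E phenol: 2-hydroxy-3,4,5-trimethoxyphenyl ether of 23 | COc1cc(OC)c(Oc2cc(OC)c(Oc3cc(OC)c(OC)c(OC)c3Oc4cc(OC)c(OC)c(Oc5cc(OC)c(OC)c(OC)c5O)c4)c(OC)c2)c(OC)c1 | intermediate
31 | (3,4,5-trimethoxyphenyl)boronic acid | COc1cc(B(O)O)cc(OC)c1OC | starting material
32 | 5-bromo-1,3-dimethoxy-2-(3,4,5-trimethoxyphenoxy)benzene | COc1cc(Br)cc(OC)c1Oc2cc(OC)c(OC)c(OC)c2 | intermediate
33 | [3,5-dimethoxy-4-(3,4,5-trimethoxyphenoxy)phenyl]lithium | [Li]c1cc(OC)c(Oc2cc(OC)c(OC)c(OC)c2)c(OC)c1 | intermediate (not isolated)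
34 | lithium [3,5-dimethoxy-4-(3,4,5-trimethoxyphenoxy)phenyl]tri(propan-2-yloxy)borate | [Li+].CC(C)O[B-](OC(C)C)(OC(C)C)c1cc(OC)c(Oc2cc(OC)c(OC)c(OC)c2)c(OC)c1 | intermediate (not isolated)
35 | [3,5-dimethoxy-4-(3,4,5-trimethoxyphenoxy)phenyl]boronic acid (rings F–G donor) | OB(O)c1cc(OC)c(Oc2cc(OC)c(OC)c(OC)c2)c(OC)c1 | intermediate
36 | octadeca-O-methyl ether of the target (all 18 OH as OMe) | COc1cc(OC)c(Oc2cc(OC)c(Oc3cc(OC)c(OC)c(OC)c3Oc4cc(OC)c(OC)c(Oc5cc(OC)c(OC)c(OC)c5Oc6cc(OC)c(Oc7cc(OC)c(OC)c(OC)c7)c(OC)c6)c4)c(OC)c2)c(OC)c1 | intermediate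
37 | CNP0130704.0 (heptameric fuhalol-type phlorotannin, free octadecaol, achiral) | Oc1cc(O)c(Oc2cc(O)c(Oc3cc(O)c(O)c(O)c3Oc3cc(O)c(O)c(Oc4cc(O)c(O)c(O)c4Oc4cc(O)c(Oc5cc(O)c(O)c(O)c5)c(O)c4)c3)c(O)c2)c(O)c1 | target

Total step count: 18. Longest linear sequence: 14 steps (steps 1–7, 10–14, 17 and 18).

Steps most likely to fail

1. Step 7 (and its repeat, step 14). Hydrogen uptake may run past the alkene, and the saturated ether cannot aromatize; the acid-labile enol ether may also hydrolyse before the ring opens. The fallback sets out from 10 and 11 and needs no hydrogenation. The alkoxide 13 would be quenched with aqueous NH4Cl instead of MeOTf to give 4-{[2,6-dimethoxy-4-(2,4,6-trimethoxyphenoxy)phenoxy]ethynyl}-4-hydroxy-2,3-dimethoxycyclobut-2-en-1-one F1. Heating in p-xylene at 138 °C should take it through the alkynyl variant of the ring expansion (ketene, closure to a ring diradical, hydrogen transfer from OH) to 5-[2,6-dimethoxy-4-(2,4,6-trimethoxyphenoxy)phenoxy]-2,3-dimethoxycyclohexa-2,5-diene-1,4-dione F2. Na2S2O4 in THF/H2O should reduce this to 5-[2,6-dimethoxy-4-(2,4,6-trimethoxyphenoxy)phenoxy]-2,3-dimethoxybenzene-1,4-diol F3. MeI (1 equiv) with K2CO3 in acetone should then methylate the less shielded hydroxyl, the one next to the ring C–H, which comes back to the route at 17.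

2. Step 10 (and likewise step 17). C–O reductive elimination at a phenoxide flanked on both sides may be slow, so that protodeboronation and homocoupling of the boronic acid and copper-mediated oxidation of the electron-rich phenol take over. The fallback is a metal-free arylation and sets out from 21. NIS in MeCN (ipso-iododeboronation) should give (5-iodo-2,3-dimethoxyphenoxy)tri(propan-2-yl)silane F4. mCPBA and TsOH·H2O in MeCN, then 1,3,5-trimethoxybenzene, should give {3,4-dimethoxy-5-[tri(propan-2-yl)silyloxy]phenyl}(2,4,6-trimethoxyphenyl)iodonium 4-methylbenzenesulfonate F5. The potassium phenoxide of 17 (KOtBu, THF, 0 °C → rt) should then take the less electron-rich aryl group from iodine by ligand coupling, which comes back to the route at 22.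

3. Step 18. Cleavage may stop short of all eighteen methyl ethers, and the free pyrogallol-type rings may oxidise in air during isolation. The fallback sets out from 36: after the BBr3 treatment the crude polyphenol would be acetylated without isolation (Ac2O, pyridine, rt) to the octadeca-O-acetate of the target F6, which can be chromatographed in air and separated from under-cleaved material. NaOMe (cat.) in degassed MeOH under Ar, then an acidic ion-exchange resin, should give 37.

Further compounds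

F1 | step 7 | 4-{[2,6-dimethoxy-4-(2,4,6-trimethoxyphenoxy)phenoxy]ethynyl}-4-hydroxy-2,3-dimethoxycyclobut-2-en-1-one (racemic) | COc1cc(OC)c(Oc2cc(OC)c(OC#CC3(O)C(OC)=C(OC)C3=O)c(OC)c2)c(OC)c1
F2 | step 7 | 5-[2,6-dimethoxy-4-(2,4,6-trimethoxyphenoxy)phenoxy]-2,3-dimethoxycyclohexa-2,5-diene-1,4-dione | COc1cc(OC)c(Oc2cc(OC)c(OC3=CC(=O)C(OC)=C(OC)C3=O)c(OC)c2)c(OC)c1
F3 | step 7 | 5-[2,6-dimethoxy-4-(2,4,6-trimethoxyphenoxy)phenoxy]-2,3-dimethoxybenzene-1,4-diol | COc1cc(OC)c(Oc2cc(OC)c(Oc3cc(O)c(OC)c(OC)c3O)c(OC)c2)c(OC)c1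
F4 | step 10 | (5-iodo-2,3-dimethoxyphenoxy)tri(propan-2-yl)silane | COc1cc(I)cc(O[Si](C(C)C)(C(C)C)C(C)C)c1OC
F5 | step 10 | {3,4-dimethoxy-5-[tri(propan-2-yl)silyloxy]phenyl}(2,4,6-trimethoxyphenyl)iodonium 4-methylbenzenesulfonate | COc1cc([I+]c2c(OC)cc(OC)cc2OC)cc(O[Si](C(C)C)(C(C)C)C(C)C)c1OC.Cc1ccc(S(=O)(=O)[O-])cc1
F6 | step 18 | octadeca-O-acetate of the target | CC(=O)Oc1cc(OC(C)=O)c(Oc2cc(OC(C)=O)c(Oc3cc(OC(C)=O)c(OC(C)=O)c(OC(C)=O)c3Oc4cc(OC(C)=O)c(OC(C)=O)c(Oc5cc(OC(C)=O)c(OC(C)=O)c(OC(C)=O)c5Oc6cc(OC(C)=O)c(Oc7cc(OC(C)=O)c(OC(C)=O)c(OC(C)=O)c7)c(OC(C)=O)c6)c4)c(OC(C)=O)c2)c(OC(C)=O)c1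
A1 | direct plan | 6-bromo-2,3,4-tris(benzyloxy)benzaldehyde | O=Cc1c(Br)cc(OCc2ccccc2)c(OCc3ccccc3)c1OCc4ccccc4
A2 | direct plan | 2,6-bis(benzyloxy)-4-[2,4,6-tris(benzyloxy)phenoxy]phenol | Oc1c(OCc2ccccc2)cc(Oc3c(OCc4ccccc4)cc(OCc5ccccc5)cc3OCc6ccccc6)cc1OCc7ccccc7
A3 | direct plan | 2,4,6-tris(benzyloxy)phenol | Oc1c(OCc2ccccc2)cc(OCc3ccccc3)cc1OCc4ccccc4
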